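**Retrosynthetic overview**
- The target is the meso (2R,3S) 1,4-diaryl-2,3-dimethylbutane. Both stereocentres and all four free phenols are traced back to one operation: syn-addition of H2 to the O-benzylated (Z)-alkene ArCH2–C(CH3)=C(CH3)–CH2Ar.
- That (Z)-alkene is cut at both benzylic CH2–C(CH3) bonds into three components: but-2-yne (C2, C3 and both methyl groups) and two molecules of one benzylic chloride. They are joined in one flask by cobalt-catalysed syn-benzylzincation, then palladium-catalysed Negishi coupling of the alkenylzinc.
- Enabling feature: the vicinal CH(CH3)–CH(CH3) pair C2/C3 of the butane chain carries two identical CH2–aryl arms (ring A = ring B = 3,4-dihydroxy-5-methoxyphenyl) and is bisected by a mirror plane. It is the reduced, doubly benzylated image of the C≡C bond of but-2-yne, so regiochemistry is moot and cis-carbometalation geometry becomes the meso configuration.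
- The benzylic chloride comes from 5-hydroxyvanillin by O-benzylation, reduction and chlorination.
- No ring is formed in the route; both benzene rings are bought intact.

Key step: step 4

Remark on the chemistry: the stereodescriptors of the target correspond to (2R,3S) with identical aryl groups, i.e. the achiral meso diastereomer, so only the relative configuration has to be controlled.

**Step 1**
Reactants: 1 3,4-dihydroxy-5-methoxybenzaldehyde (5-hydroxyvanillin)
Product: 2 3,4-bis(benzyloxy)-5-methoxybenzaldehyde
Conditions: BnBr (2.3 equiv), K2CO3 (3 equiv), DMF, 60 °C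
Reagents that add atoms: benzyl bromide, BrCc1ccccc1
Why: Williamson ether synthesis on both acidic catechol hydroxyls should proceed cleanly, the aldehyde being inert to carbonate base.

**Step 2**
Reactants: 2 3,4-bis(benzyloxy)-5-methoxybenzaldehyde
Product: 3 [3,4-bis(benzyloxy)-5-methoxyphenyl]methanol
Conditions: NaBH4, MeOH/THF, 0 °C
Reagents that add atoms: none
Why: Borohydride reduction of an aryl aldehyde to the benzylic alcohol is chemoselective and leaves the aryl ethers untouched.

**Step 3**
Reactants: 3 [3,4-bis(benzyloxy)-5-methoxyphenyl]methanol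
Product: 4 1,2-bis(benzyloxy)-5-(chloromethyl)-3-methoxybenzene
Conditions: SOCl2 (1.2 equiv), DMF (cat.), CH2Cl2, 0 °C to rt
Reagents that add atoms: thionyl chloride, O=S(Cl)Cl
Why: Deoxychlorination of an electron-rich benzylic alcohol through its chlorosulfite is the standard entry to 3,4,5-trialkoxybenzyl chlorides and should tolerate the benzyl ethers at low temperature.

**Step 4**
Reactants: 4 1,2-bis(benzyloxy)-5-(chloromethyl)-3-methoxybenzene (two molecules: one converted into the zinc reagent, one used as the electrophile), 5 but-2-yne
Product: 8 (Z)-1,4-bis[3,4-bis(benzyloxy)-5-methoxyphenyl]-2,3-dimethylbut-2-ene, via benzylic zinc chloride 6 (not isolated), via (Z)-alkenylzinc chloride 7 (not isolated)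
Conditions: (a) 4 (1.0 equiv), Zn dust, LiCl, THF, 25 °C; (b) 5 (1.5 equiv), CoBr2 (5 mol %), P(4-MeOC6H4)3 (10 mol %), EtCN–THF, sealed vessel, 25 to 60 °C; (c) purge excess 5 with argon, then 4 (1.1 equiv), Pd(PPh3)4 (3 mol %), 50 °C
Reagents that add atoms: none
Why: Transmetalation of benzylic zinc chloride 6 to low-valent cobalt gives a benzylcobalt species that inserts but-2-yne suprafacially (cis), forming the first benzylic CH2–C(CH3) bond, and transmetalation back to zinc with retention releases the (Z)-alkenylzinc chloride 7. Zerovalent palladium then adds oxidatively to the C–Cl bond of a second molecule of 4, takes over the alkenyl group from zinc with retention of geometry and forms the second CH2–C(CH3) bond by reductive elimination. The closest known reaction types are the cobalt-catalysed syn-benzylzincation (carbozincation) of internal dialkylalkynes with in-flask trapping of the alkenylzinc, and the Negishi coupling of alkenylzinc halides with benzylic halides. No ring is closed and no stereocentre is formed; what is set is the (Z) double-bond geometry, controlled by the cis mode of migratory insertion and by stereoretentive transmetalation and reductive elimination, and this geometry later encodes the meso configuration. The step needs mono-insertion and cis-selectivity without E/Z leakage: the symmetry of but-2-yne removes any regiochemical issue, the alkenylzinc should be far less prone than the benzylic zinc to add to a second alkyne, the excess alkyne is purged before palladium is added, and the aryl ethers are inert to organozinc, cobalt and palladium.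

**Step 5**
Reactants: 8 (Z)-1,4-bis[3,4-bis(benzyloxy)-5-methoxyphenyl]-2,3-dimethylbut-2-ene
Product: 10 meso-(2R,3S)-1,4-bis(3,4-dihydroxy-5-methoxyphenyl)-2,3-dimethylbutane, via tetraphenol (Z)-alkene 9 (not isolated)
Conditions: H2 (4 bar), 10% Pd/C, EtOAc/EtOH (1:1), rt
Reagents that add atoms: none
Why: Heterogeneous hydrogenolysis of the four aryl benzyl ethers followed by suprafacial (syn) hydrogenation of the tetrasubstituted (Z)-alkene, a reduction with close precedent on (Z)-1,4-diaryl-2,3-dimethylbut-2-enes, should set both stereocentres at once: cis delivery of two hydrogens to either of the two equivalent faces of the (Z)-alkene can only give the meso (2R,3S) diastereomer.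

**Compound list**
1 | 3,4-dihydroxy-5-methoxybenzaldehyde (5-hydroxyvanillin) | COc1cc(C=O)cc(O)c1O | starting material
2 | 3,4-bis(benzyloxy)-5-methoxybenzaldehyde | COc1cc(C=O)cc(OCc2ccccc2)c1OCc1ccccc1 | intermediate
3 | [3,4-bis(benzyloxy)-5-methoxyphenyl]methanol | COc1cc(CO)cc(OCc2ccccc2)c1OCc1ccccc1 | intermediate
4 | 1,2-bis(benzyloxy)-5-(chloromethyl)-3-methoxybenzene | COc1cc(CCl)cc(OCc2ccccc2)c1OCc1ccccc1 | intermediate
5 | but-2-yne | CC#CC | starting material
6 | [3,4-bis(benzyloxy)-5-methoxybenzyl]zinc chloride (not isolated) | COc1cc(C[Zn]Cl)cc(OCc2ccccc2)c1OCc1ccccc1 | intermediate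
7 | (Z)-{4-[3,4-bis(benzyloxy)-5-methoxyphenyl]-3-methylbut-2-en-2-yl}zinc chloride (not isolated) | C/C(Cc1cc(OC)c(OCc2ccccc2)c(OCc2ccccc2)c1)=C(\C)[Zn]Cl | intermediate
8 | (Z)-1,4-bis[3,4-bis(benzyloxy)-5-methoxyphenyl]-2,3-dimethylbut-2-ene | C/C(Cc1cc(OC)c(OCc2ccccc2)c(OCc2ccccc2)c1)=C(\C)Cc1cc(OC)c(OCc2ccccc2)c(OCc2ccccc2)c1 | intermediate
9 | (Z)-1,4-bis(3,4-dihydroxy-5-methoxyphenyl)-2,3-dimethylbut-2-ene (not isolated) | C/C(Cc1cc(O)c(O)c(OC)c1)=C(\C)Cc1cc(O)c(O)c(OC)c1 | intermediate
10 | meso-(2R,3S)-1,4-bis(3,4-dihydroxy-5-methoxyphenyl)-2,3-dimethylbutane | COc1cc(C[C@@H](C)[C@@H](C)Cc2cc(O)c(O)c(OC)c2)cc(O)c1O | target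

**Step count and risks**
Total step count: 5. Longest linear sequence: 5 steps (from 1 to 10).

Steps most likely to fail:

1. Step 4. The carbozincation of the volatile alkyne may stall, cobalt may divert but-2-yne into cyclotrimerisation, the benzylic zinc may homocouple during insertion, or the alkenylzinc may be protonated before it is cross-coupled. Fallback, setting out from 5: syn-diboration with bis(pinacolato)diboron (Pt(PPh3)4 cat., DMF, 80 °C, sealed vessel) should give (Z)-2,3-bis(4,4,5,5-tetramethyl-1,3,2-dioxaborolan-2-yl)but-2-ene F1. Two-fold Suzuki–Miyaura coupling of F1 with chloride 4 (Pd(OAc)2, SPhos, K3PO4, THF/H2O, 60 °C) then forms the same two benzylic CH2–C(CH3) bonds, keeps the cis geometry of the diboration, and comes back to the route at 8.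

2. Step 5. Palladium may move the double bond into conjugation with an aryl ring before hydrogen is added, which would erode the syn-fidelity and the meso purity, or the hindered tetrasubstituted alkene may be reduced incompletely. Fallback, setting out from 8: the C=C reduction is separated from the deprotection. Homogeneous hydrogenation with the cationic iridium complex [Ir(cod)(PCy3)(py)]PF6 (H2, 50 bar, CH2Cl2, rt) adds H2 in an inner-sphere cis manner and leaves the benzyl ethers intact. It should give meso-(2R,3S)-1,4-bis[3,4-bis(benzyloxy)-5-methoxyphenyl]-2,3-dimethylbutane F2, which can be purified by crystallisation. Hydrogenolysis of F2 (H2, 1 bar, Pd(OH)2/C, EtOAc/MeOH) comes back to the route at 10.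

3. Step 3. The HCl released may promote Friedel–Crafts self-alkylation of the electron-rich benzylic chloride or partial loss of a benzyl ether on concentration. Fallback, setting out from 3: neutral Appel bromination (CBr4, PPh3, CH2Cl2, 0 °C) should give 1,2-bis(benzyloxy)-5-(bromomethyl)-3-methoxybenzene F3. F3 takes the place of 4 in the three-component coupling under the conditions of step 4, through [3,4-bis(benzyloxy)-5-methoxybenzyl]zinc bromide F4 and (Z)-{4-[3,4-bis(benzyloxy)-5-methoxyphenyl]-3-methylbut-2-en-2-yl}zinc bromide F5, and comes back to the route at 8.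

**Further compounds**
F1 | step 4 | (Z)-2,3-bis(4,4,5,5-tetramethyl-1,3,2-dioxaborolan-2-yl)but-2-ene | C/C(B1OC(C)(C)C(C)(C)O1)=C(\C)B1OC(C)(C)C(C)(C)O1
F2 | step 5 | meso-(2R,3S)-1,4-bis[3,4-bis(benzyloxy)-5-methoxyphenyl]-2,3-dimethylbutane | COc1cc(C[C@@H](C)[C@@H](C)Cc2cc(OCc3ccccc3)c(OCc3ccccc3)c(OC)c2)cc(OCc2ccccc2)c1OCc1ccccc1
F3 | step 3 | 1,2-bis(benzyloxy)-5-(bromomethyl)-3-methoxybenzene | COc1cc(CBr)cc(OCc2ccccc2)c1OCc1ccccc1
F4 | step 3 | [3,4-bis(benzyloxy)-5-methoxybenzyl]zinc bromide | COc1cc(C[Zn]Br)cc(OCc2ccccc2)c1OCc1ccccc1
F5 | step 3 | (Z)-{4-[3,4-bis(benzyloxy)-5-methoxyphenyl]-3-methylbut-2-en-2-yl}zinc bromide | C/C(Cc1cc(OC)c(OCc2ccccc2)c(OCc2ccccc2)c1)=C(\C)[Zn]Br
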